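Both ε-rings carry a quaternary C1 flanked by C2 (bearing a CH2–CH= chain) and by C6, the allylic terminus of the C4=C5(Me) alkene, with C4 unsubstituted. Each C6–C7 bond is therefore traced back to a C4 carbinol with a C5(Me)=C6 alkene, etherified as O–CH2SnBu3. Tin–lithium exchange triggers a [2,3]-Wittig shift that moves this carbon to C6 on the face of the C4–O bond while the alkene returns to C4=C5; the trans carbinol gives the 2,6-trans ring B, the cis carbinol the 2,6-cis ring A. Both carbinols arise from ring-expanded (R)-α-campholenic aldehyde, which supplies C1, C2 and the C2 stereocentre; C20 phosphonium salts and a C10 dialdehyde build the polyene.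

Key step: step 13

Remark: ring atoms carry carotenoid numbers (C1 = CMe2, C2 bears the C5 side chain, C6 bears C7; ring A = prenyl ring, ring B = hydroxyprenyl ring), and enantiopure (R)-α-campholenic aldehyde is taken as purchasable (otherwise one step from (−)-α-pinene oxide with ZnBr2).

Step 1
Reactants: 1 (R)-α-campholenic aldehyde
Product: 2 (4R)-4-(2,2-dimethoxyethyl)-1,5,5-trimethylcyclopent-1-ene
Conditions: HC(OMe)3, MeOH, PPTS (cat.), rt
Reagents that add atoms: trimethyl orthoformate, COC(OC)OC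
Why: Acid-catalysed acetalisation with the orthoformate as water scavenger masks the aldehyde for the ozonolysis and the basic steps ahead, and the weak acid leaves the ring alkene and the stereocentre alone.

Step 2
Reactants: 2 (4R)-4-(2,2-dimethoxyethyl)-1,5,5-trimethylcyclopent-1-ene
Product: 4 (3R)-3-(2,2-dimethoxyethyl)-4,4-dimethyl-5-oxohexanal, via secondary ozonide 3 (not isolated)
Conditions: O3, CH2Cl2, −78 °C (stopped at first excess); then PPh3, −78 °C to rt
Reagents that add atoms: ozone, [O-][O+]=O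
Why: Ozonolysis (Criegee mechanism) with reductive work-up cleaves the only alkene to a methyl ketone and an aldehyde, the acetal reacting far more slowly with ozone than the trisubstituted alkene.

Step 3
Reactants: 4 (3R)-3-(2,2-dimethoxyethyl)-4,4-dimethyl-5-oxohexanal
Product: 6 (5R)-5-(2,2-dimethoxyethyl)-6,6-dimethylcyclohex-2-en-1-one, via aldol 5 (not isolated)
Conditions: KOH, MeOH, 0 °C to rt
Reagents that add atoms: none
Why: Intramolecular aldol condensation closes the six-membered ring because the ketone can enolise only at its methyl group (the other flank is quaternary), and E1cB loss of water should drive it to the conjugated enone.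

Step 4
Reactants: 6 (5R)-5-(2,2-dimethoxyethyl)-6,6-dimethylcyclohex-2-en-1-one
Product: 7 (5R)-5-(2,2-dimethoxyethyl)-2-iodo-6,6-dimethylcyclohex-2-en-1-one
Conditions: I2, pyridine, CH2Cl2, 0 °C to rt
Reagents that add atoms: iodine, II
Why: α-Iodination of an enone by pyridine conjugate addition, iodination of the enolate and elimination functionalises only the α-carbon, the future C5.

Step 5
Reactants: 7 (5R)-5-(2,2-dimethoxyethyl)-2-iodo-6,6-dimethylcyclohex-2-en-1-one
Product: 8 (5R)-5-(2,2-dimethoxyethyl)-2,6,6-trimethylcyclohex-2-en-1-one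
Conditions: MeB(OH)2, Pd(OAc)2 (cat.), SPhos, K3PO4, toluene/H2O, 80 °C
Reagents that add atoms: methylboronic acid, CB(O)O
Why: Suzuki–Miyaura coupling of the α-iodoenone with methylboronic acid installs the C5 methyl group under basic conditions that the acetal tolerates.

Step 6
Reactants: 8 (5R)-5-(2,2-dimethoxyethyl)-2,6,6-trimethylcyclohex-2-en-1-one
Product: 9 (1S,4R,6S)-4-(2,2-dimethoxyethyl)-1,3,3-trimethyl-7-oxabicyclo[4.1.0]heptan-2-one
Conditions: 30% H2O2, NaOH (cat.), MeOH, 0 °C
Reagents that add atoms: hydrogen peroxide, OO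
Why: Weitz–Scheffer epoxidation, in which hydroperoxide should add to C4 anti to the C2 side chain (as in 5-substituted 2-methylcyclohexenones such as carvone) before the enolate closes the oxirane, so both epoxide carbons are set on the face opposite the side chain.

Step 7
Reactants: 9 (1S,4R,6S)-4-(2,2-dimethoxyethyl)-1,3,3-trimethyl-7-oxabicyclo[4.1.0]heptan-2-one
Product: 11 (1S,5R)-5-(2,2-dimethoxyethyl)-2,4,4-trimethylcyclohex-2-en-1-ol (C4–OH trans to the C2 chain), via epoxy hydrazone 10 (not isolated)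
Conditions: N2H4·H2O, AcOH (cat.), MeOH, 0 °C to rt
Reagents that add atoms: none
Why: Wharton transposition, in which the hydrazone fragments with loss of N2, moves the alkene to C5=C6 and frees the C4 oxygen with its configuration unchanged, so the carbinol should be trans to the C2 chain.

Step 8
Reactants: 11 (1S,5R)-5-(2,2-dimethoxyethyl)-2,4,4-trimethylcyclohex-2-en-1-ol
Product: 12 2-[(1R,5S)-5-hydroxy-2,2,4-trimethylcyclohex-3-en-1-yl]acetaldehyde
Conditions: PPTS (cat.), acetone/H2O, 40 °C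
Reagents that add atoms: water, O
Why: Mild acetal hydrolysis frees the aldehyde without ionising the allylic alcohol, and the trans 1,3-relationship rules out a bridged lactol.

Step 9
Reactants: 12 2-[(1R,5S)-5-hydroxy-2,2,4-trimethylcyclohex-3-en-1-yl]acetaldehyde
Product: 13 ethyl (2E)-4-[(1S,5S)-5-hydroxy-2,2,4-trimethylcyclohex-3-en-1-yl]-2-methylbut-2-enoate
Conditions: Ph3P=C(CH3)CO2Et, CH2Cl2, rt
Reagents that add atoms: ethyl 2-(triphenyl-λ5-phosphanylidene)propanoate, CCOC(=O)C(C)=P(c1ccccc1)(c1ccccc1)c1ccccc1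
Why: Wittig olefination with the stabilised α-methyl ylide should give the E trisubstituted enoate and tolerates the free hydroxyl.

Step 10
Reactants: 13 ethyl (2E)-4-[(1S,5S)-5-hydroxy-2,2,4-trimethylcyclohex-3-en-1-yl]-2-methylbut-2-enoate
Product: 14 (1S,5S)-5-[(2E)-4-hydroxy-3-methylbut-2-en-1-yl]-2,4,4-trimethylcyclohex-2-en-1-ol
Conditions: i-Bu2AlH (excess), CH2Cl2, −78 °C; aq. potassium sodium tartrate
Reagents that add atoms: none
Why: 1,2-Reduction of the α,β-unsaturated ester by the aluminium hydride gives the primary allylic alcohol and leaves both alkenes untouched.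

Step 11
Reactants: 14 (1S,5S)-5-[(2E)-4-hydroxy-3-methylbut-2-en-1-yl]-2,4,4-trimethylcyclohex-2-en-1-ol
Product: 15 (1S,5S)-5-[(2E)-4-(tert-butyldiphenylsilyloxy)-3-methylbut-2-en-1-yl]-2,4,4-trimethylcyclohex-2-en-1-ol
Conditions: TBDPSCl (1.05 equiv), imidazole, CH2Cl2, 0 °C
Reagents that add atoms: tert-butyl(chloro)diphenylsilane, CC(C)(C)[Si](Cl)(c1ccccc1)c1ccccc1
Why: Silylation with the bulky chlorosilane selects the primary hydroxyl over the hindered secondary one, and this ether withstands KH, n-BuLi, the oxidation, the olefination, the hydride and the mildly acidic salt formation that follow.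

Step 12
Reactants: 15 (1S,5S)-5-[(2E)-4-(tert-butyldiphenylsilyloxy)-3-methylbut-2-en-1-yl]-2,4,4-trimethylcyclohex-2-en-1-ol
Product: 16 tributyl[({(1S,5S)-5-[(2E)-4-(tert-butyldiphenylsilyloxy)-3-methylbut-2-en-1-yl]-2,4,4-trimethylcyclohex-2-en-1-yl}oxy)methyl]stannane
Conditions: KH, THF, 0 °C; then Bu3SnCH2I, rt
Reagents that add atoms: (iodomethyl)tributylstannane, CCCC[Sn](CCCC)(CCCC)CI
Why: Williamson etherification of the potassium alkoxide with the primary iodide gives the stannylmethyl ether with the C4 configuration retained, since no bond to C4 is broken.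

Step 13
Reactants: 16 tributyl[({(1S,5S)-5-[(2E)-4-(tert-butyldiphenylsilyloxy)-3-methylbut-2-en-1-yl]-2,4,4-trimethylcyclohex-2-en-1-yl}oxy)methyl]stannane
Product: 18 {(1S,5R)-5-[(2E)-4-(tert-butyldiphenylsilyloxy)-3-methylbut-2-en-1-yl]-2,6,6-trimethylcyclohex-2-en-1-yl}methanol (ring B; C7 trans to the C2 chain), via alkoxymethyllithium 17 (not isolated)
Conditions: n-BuLi, THF, −78 °C; then H2O
Reagents that add atoms: none
Why: Tin–lithium exchange at −78 °C gives the alkoxymethyllithium 17, whose carbanion carbon bonds to C6 through a five-membered envelope transition state while the C4–O bond breaks and the alkene shifts to C4=C5, an irreversible [2,3]-sigmatropic shift that trades a carbanion for an alkoxide. The closest known reaction is the Wittig–Still rearrangement of stannylmethyl ethers of cyclohex-2-enols, which proceeds with 1,3-chirality transfer. No ring is closed. The new stereocentre C6 is controlled by the C4 carbinol carbon: the shift is suprafacial, so C7 should arrive on the face that held the oxygen, anti to the C2 chain, giving the 2,6-trans ring B. The step needs complete facial fidelity and [2,3] over [1,2] selectivity, and the cyclic transition state, the single allylic terminus, the pseudoaxial C4–O bond (favoured by strain against the C5 methyl, with the C2 chain equatorial) and the low temperature should secure both.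

Step 14
Reactants: 18 {(1S,5R)-5-[(2E)-4-(tert-butyldiphenylsilyloxy)-3-methylbut-2-en-1-yl]-2,6,6-trimethylcyclohex-2-en-1-yl}methanol
Product: 19 (1S,5R)-5-[(2E)-4-(tert-butyldiphenylsilyloxy)-3-methylbut-2-en-1-yl]-2,6,6-trimethylcyclohex-2-ene-1-carbaldehyde
Conditions: Dess–Martin periodinane, pyridine, CH2Cl2, 0 °C; used crude at once
Reagents that add atoms: none
Why: Dess–Martin oxidation buffered with pyridine gives the β,γ-unsaturated aldehyde under near-neutral conditions, which should limit epimerisation at C6 and migration of the alkene into conjugation.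

Step 15
Reactants: 19 (1S,5R)-5-[(2E)-4-(tert-butyldiphenylsilyloxy)-3-methylbut-2-en-1-yl]-2,6,6-trimethylcyclohex-2-ene-1-carbaldehyde; 20 triethyl (E)-3-methyl-4-phosphonocrotonate
Product: 22 ethyl (2E,4E)-5-{(1S,5R)-5-[(2E)-4-(tert-butyldiphenylsilyloxy)-3-methylbut-2-en-1-yl]-2,6,6-trimethylcyclohex-2-en-1-yl}-3-methylpenta-2,4-dienoate, via sodium phosphonate 21 (not isolated)
Conditions: 20, NaN(SiMe3)2, THF, −78 °C; then 19, −78 to 0 °C
Reagents that add atoms: none
Why: Horner–Wadsworth–Emmons olefination with the sodium phosphonate, preformed at −78 °C so that no free amide base meets the aldehyde, should add to the hindered carbonyl faster than it enolises a C6 centre that already holds the less strained trans arrangement and give the E C7=C8 bond, any 2Z ester being removed by chromatography.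

Step 16
Reactants: 22 ethyl (2E,4E)-5-{(1S,5R)-5-[(2E)-4-(tert-butyldiphenylsilyloxy)-3-methylbut-2-en-1-yl]-2,6,6-trimethylcyclohex-2-en-1-yl}-3-methylpenta-2,4-dienoate
Product: 23 (2E,4E)-5-{(1S,5R)-5-[(2E)-4-(tert-butyldiphenylsilyloxy)-3-methylbut-2-en-1-yl]-2,6,6-trimethylcyclohex-2-en-1-yl}-3-methylpenta-2,4-dien-1-ol
Conditions: i-Bu2AlH, CH2Cl2, −78 °C; aq. potassium sodium tartrate
Reagents that add atoms: none
Why: 1,2-Reduction of the dienoate gives the C11 dienol without touching the silyl ether or the alkenes.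

Step 17
Reactants: 23 (2E,4E)-5-{(1S,5R)-5-[(2E)-4-(tert-butyldiphenylsilyloxy)-3-methylbut-2-en-1-yl]-2,6,6-trimethylcyclohex-2-en-1-yl}-3-methylpenta-2,4-dien-1-ol
Product: 24 [(2E,4E)-5-{(1S,5R)-5-[(2E)-4-(tert-butyldiphenylsilyloxy)-3-methylbut-2-en-1-yl]-2,6,6-trimethylcyclohex-2-en-1-yl}-3-methylpenta-2,4-dien-1-yl]triphenylphosphonium bromide
Conditions: Ph3P·HBr, CH2Cl2, 0 °C to rt
Reagents that add atoms: triphenylphosphine hydrobromide, [Br-].c1ccc(cc1)[PH+](c1ccccc1)c1ccccc1
Why: SN1-type substitution, in which the protonated dienol ionises to a pentadienyl cation that the phosphine captures at the terminal carbon, is the standard way to end-group Wittig salts and should spare the robust silyl ether.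

Step 18
Reactants: 24 [(2E,4E)-5-{(1S,5R)-5-[(2E)-4-(tert-butyldiphenylsilyloxy)-3-methylbut-2-en-1-yl]-2,6,6-trimethylcyclohex-2-en-1-yl}-3-methylpenta-2,4-dien-1-yl]triphenylphosphonium bromide
Product: 25 [(2E,4E)-5-{(1S,5R)-5-[(2E)-4-hydroxy-3-methylbut-2-en-1-yl]-2,6,6-trimethylcyclohex-2-en-1-yl}-3-methylpenta-2,4-dien-1-yl]triphenylphosphonium bromide
Conditions: HF·pyridine, pyridine, THF, 0 °C to rt; aq. NaBr wash
Reagents that add atoms: none
Why: Fluoride-mediated desilylation under buffered, non-basic conditions frees the primary hydroxyl without forming the ylide or adding HF to the alkenes.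

Step 19
Reactants: 11 (1S,5R)-5-(2,2-dimethoxyethyl)-2,4,4-trimethylcyclohex-2-en-1-ol
Product: 26 (5S)-5-(2,2-dimethoxyethyl)-2,4,4-trimethylcyclohex-2-en-1-one
Conditions: MnO2 (excess), CH2Cl2, rt
Reagents that add atoms: none
Why: Allylic oxidation with MnO2 is selective for the allylic carbinol and erases the C4 configuration so that it can be reset.

Step 20
Reactants: 26 (5S)-5-(2,2-dimethoxyethyl)-2,4,4-trimethylcyclohex-2-en-1-one
Product: 27 (1R,5R)-5-(2,2-dimethoxyethyl)-2,4,4-trimethylcyclohex-2-en-1-ol (C4–OH cis to the C2 chain)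
Conditions: NaBH4, CeCl3·7H2O, MeOH, −78 °C
Reagents that add atoms: none
Why: Luche 1,2-reduction, in which hydride should add to the carbonyl face anti to the C2 chain (the carvone to cis-carveol pattern), places the hydroxyl cis to that chain; any trans epimer is 11 and can rejoin the ring B branch.

Step 21
Reactants: 27 (1R,5R)-5-(2,2-dimethoxyethyl)-2,4,4-trimethylcyclohex-2-en-1-ol
Product: 28 tributyl({[(1R,5R)-5-(2,2-dimethoxyethyl)-2,4,4-trimethylcyclohex-2-en-1-yl]oxy}methyl)stannane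
Conditions: KH, THF, 0 °C; then Bu3SnCH2I, rt
Reagents that add atoms: (iodomethyl)tributylstannane, CCCC[Sn](CCCC)(CCCC)CI
Why: Williamson etherification as in step 12 gives the cis stannylmethyl ether without touching the acetal or the C4 centre.

Step 22
Reactants: 28 tributyl({[(1R,5R)-5-(2,2-dimethoxyethyl)-2,4,4-trimethylcyclohex-2-en-1-yl]oxy}methyl)stannane
Product: 30 [(1R,5R)-5-(2,2-dimethoxyethyl)-2,6,6-trimethylcyclohex-2-en-1-yl]methanol (ring A; C7 cis to the C2 chain), via alkoxymethyllithium 29 (not isolated)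
Conditions: n-BuLi, THF, −78 °C; then H2O
Reagents that add atoms: none
Why: The same suprafacial Wittig–Still [2,3] shift as in step 13 should deliver C7 to C6 syn to the departing C4 oxygen, now cis to the C2 chain, through the conformer with the C4–O bond and the small acetal chain both axial.

Step 23
Reactants: 30 [(1R,5R)-5-(2,2-dimethoxyethyl)-2,6,6-trimethylcyclohex-2-en-1-yl]methanol
Product: 31 2-[(1R,5R)-5-(hydroxymethyl)-4,6,6-trimethylcyclohex-3-en-1-yl]acetaldehyde
Conditions: PPTS (cat.), acetone/H2O, 40 °C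
Reagents that add atoms: water, O
Why: Acetal hydrolysis frees the aldehyde while the primary homoallylic alcohol is inert to the weak acid, and a seven-membered lactol form, if present, is harmless in the next step.

Step 24
Reactants: 31 2-[(1R,5R)-5-(hydroxymethyl)-4,6,6-trimethylcyclohex-3-en-1-yl]acetaldehyde
Product: 32 [(1R,5S)-2,6,6-trimethyl-5-(3-methylbut-2-en-1-yl)cyclohex-2-en-1-yl]methanol
Conditions: i-PrPPh3I (2.5 equiv), n-BuLi, THF, 0 °C; then 31, −78 °C to rt
Reagents that add atoms: isopropyltriphenylphosphonium iodide, CC(C)[P+](c1ccccc1)(c1ccccc1)c1ccccc1.[I-]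
Why: Wittig olefination with the non-stabilised isopropylidene ylide, used in excess because the hydroxyl consumes one equivalent, builds the prenyl group with no alkene geometry at stake.

Step 25
Reactants: 32 [(1R,5S)-2,6,6-trimethyl-5-(3-methylbut-2-en-1-yl)cyclohex-2-en-1-yl]methanol
Product: 33 (1R,5S)-2,6,6-trimethyl-5-(3-methylbut-2-en-1-yl)cyclohex-2-ene-1-carbaldehyde
Conditions: Dess–Martin periodinane, pyridine, CH2Cl2, 0 °C; used crude at once
Reagents that add atoms: none
Why: Buffered Dess–Martin oxidation gives the epimerisable β,γ-unsaturated aldehyde without acid or base strong enough to disturb the cis C6 centre or either alkene.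

Step 26
Reactants: 33 (1R,5S)-2,6,6-trimethyl-5-(3-methylbut-2-en-1-yl)cyclohex-2-ene-1-carbaldehyde; 20 triethyl (E)-3-methyl-4-phosphonocrotonate
Product: 35 ethyl (2E,4E)-3-methyl-5-[(1R,5S)-2,6,6-trimethyl-5-(3-methylbut-2-en-1-yl)cyclohex-2-en-1-yl]penta-2,4-dienoate, via lithium phosphonate 34 (not isolated)
Conditions: 20, LiN(SiMe3)2, THF, −78 °C; then 33, −78 to 0 °C
Reagents that add atoms: none
Why: Horner–Wadsworth–Emmons olefination, run here through the lithium phosphonate because its tight ion pair is the least basic form of the reagent and lithium activates the carbonyl, should form the E C7=C8 bond before the more fragile cis C6 centre can enolise, after which C6 is no longer α to a carbonyl.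

Step 27
Reactants: 35 ethyl (2E,4E)-3-methyl-5-[(1R,5S)-2,6,6-trimethyl-5-(3-methylbut-2-en-1-yl)cyclohex-2-en-1-yl]penta-2,4-dienoate
Product: 36 (2E,4E)-3-methyl-5-[(1R,5S)-2,6,6-trimethyl-5-(3-methylbut-2-en-1-yl)cyclohex-2-en-1-yl]penta-2,4-dien-1-ol
Conditions: i-Bu2AlH, CH2Cl2, −78 °C; aq. potassium sodium tartrate
Reagents that add atoms: none
Why: 1,2-Reduction of the dienoate gives the C11 dienol and leaves the three alkenes untouched.

Step 28
Reactants: 36 (2E,4E)-3-methyl-5-[(1R,5S)-2,6,6-trimethyl-5-(3-methylbut-2-en-1-yl)cyclohex-2-en-1-yl]penta-2,4-dien-1-ol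
Product: 37 {(2E,4E)-3-methyl-5-[(1R,5S)-2,6,6-trimethyl-5-(3-methylbut-2-en-1-yl)cyclohex-2-en-1-yl]penta-2,4-dien-1-yl}triphenylphosphonium bromide
Conditions: Ph3P·HBr, MeOH, 0 °C to rt
Reagents that add atoms: triphenylphosphine hydrobromide, [Br-].c1ccc(cc1)[PH+](c1ccccc1)c1ccccc1
Why: SN1-type phosphonium salt formation through the pentadienyl cation, as in step 17, uses acid that is consumed as the salt forms and so should spare the prenyl alkene.

Step 29
Reactants: 37 {(2E,4E)-3-methyl-5-[(1R,5S)-2,6,6-trimethyl-5-(3-methylbut-2-en-1-yl)cyclohex-2-en-1-yl]penta-2,4-dien-1-yl}triphenylphosphonium bromide; 38 (2E,4E,6E)-2,7-dimethylocta-2,4,6-trienedial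
Product: 40 (2E,4E,6E,8E,10E,12E)-2,7,11-trimethyl-13-[(1R,5S)-2,6,6-trimethyl-5-(3-methylbut-2-en-1-yl)cyclohex-2-en-1-yl]trideca-2,4,6,8,10,12-hexaenal, via ring A ylide 39 (not isolated)
Conditions: NaOMe, MeOH/CH2Cl2, 0 °C, slow addition to 38 (3 equiv); then heat in heptane (Z to E)
Reagents that add atoms: none
Why: Wittig olefination of the allylic ylide with an excess of the symmetrical dialdehyde should stop at mono-olefination (C11=C12), the Z isomer at the new bond being equilibrated thermally and the surplus dialdehyde recovered.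

Step 30
Reactants: 40 (2E,4E,6E,8E,10E,12E)-2,7,11-trimethyl-13-[(1R,5S)-2,6,6-trimethyl-5-(3-methylbut-2-en-1-yl)cyclohex-2-en-1-yl]trideca-2,4,6,8,10,12-hexaenal; 25 [(2E,4E)-5-{(1S,5R)-5-[(2E)-4-hydroxy-3-methylbut-2-en-1-yl]-2,6,6-trimethylcyclohex-2-en-1-yl}-3-methylpenta-2,4-dien-1-yl]triphenylphosphonium bromide
Product: 42 (all-E,2S,6R,2'R,6'S)-2'-[(2E)-4-hydroxy-3-methylbut-2-en-1-yl]-2-(3-methylbut-2-en-1-yl)-ε,ε-carotene (CNP0304855.1), via ring B ylide 41 (not isolated)
Conditions: NaOMe, MeOH/CH2Cl2, rt; then reflux in EtOH (Z to E), crystallisation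
Reagents that add atoms: none
Why: Wittig olefination forms C11'=C12' with methoxide as base, which the free primary hydroxyl tolerates, and thermal equilibration with crystallisation should deliver the all-E polyene without touching the four ring stereocentres.

Compound list
1 | (R)-α-campholenic aldehyde, 2-[(1R)-2,2,3-trimethylcyclopent-3-en-1-yl]acetaldehyde | O=CC[C@H]1CC=C(C)C1(C)C | starting material
2 | (4R)-4-(2,2-dimethoxyethyl)-1,5,5-trimethylcyclopent-1-ene | COC(OC)C[C@H]1CC=C(C)C1(C)C | intermediate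
3 | secondary ozonide of 2, 3-(2,2-dimethoxyethyl)-1,2,2-trimethyl-6,7,8-trioxabicyclo[3.2.1]octane (side-chain centre unchanged, bridge diastereomers) | COC(OC)C[C@H]1CC2OOC(C)(O2)C1(C)C | intermediate
4 | (3R)-3-(2,2-dimethoxyethyl)-4,4-dimethyl-5-oxohexanal | COC(OC)C[C@@H](CC=O)C(C)(C)C(C)=O | intermediate
5 | (5R)-5-(2,2-dimethoxyethyl)-3-hydroxy-6,6-dimethylcyclohexan-1-one (carbinol epimers) | COC(OC)C[C@H]1CC(O)CC(=O)C1(C)C | intermediate
6 | (5R)-5-(2,2-dimethoxyethyl)-6,6-dimethylcyclohex-2-en-1-one | COC(OC)C[C@H]1CC=CC(=O)C1(C)C | intermediate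
7 | (5R)-5-(2,2-dimethoxyethyl)-2-iodo-6,6-dimethylcyclohex-2-en-1-one | COC(OC)C[C@H]1CC=C(I)C(=O)C1(C)C | intermediate
8 | (5R)-5-(2,2-dimethoxyethyl)-2,6,6-trimethylcyclohex-2-en-1-one | COC(OC)C[C@H]1CC=C(C)C(=O)C1(C)C | intermediate
9 | (1S,4R,6S)-4-(2,2-dimethoxyethyl)-1,3,3-trimethyl-7-oxabicyclo[4.1.0]heptan-2-one (epoxide anti to the side chain) | COC(OC)C[C@H]1C[C@@H]2O[C@]2(C)C(=O)C1(C)C | intermediate
10 | hydrazone of 9 | COC(OC)C[C@H]1C[C@@H]2O[C@]2(C)C(=NN)C1(C)C | intermediate
11 | (1S,5R)-5-(2,2-dimethoxyethyl)-2,4,4-trimethylcyclohex-2-en-1-ol (C4–OH trans to the C2 chain) | COC(OC)C[C@H]1C[C@H](O)C(C)=CC1(C)C | intermediate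
12 | 2-[(1R,5S)-5-hydroxy-2,2,4-trimethylcyclohex-3-en-1-yl]acetaldehyde | O=CC[C@H]1C[C@H](O)C(C)=CC1(C)C | intermediate
13 | ethyl (2E)-4-[(1S,5S)-5-hydroxy-2,2,4-trimethylcyclohex-3-en-1-yl]-2-methylbut-2-enoate | CCOC(=O)/C(C)=C/C[C@H]1C[C@H](O)C(C)=CC1(C)C | intermediate
14 | (1S,5S)-5-[(2E)-4-hydroxy-3-methylbut-2-en-1-yl]-2,4,4-trimethylcyclohex-2-en-1-ol | OC/C(C)=C/C[C@H]1C[C@H](O)C(C)=CC1(C)C | intermediate
15 | (1S,5S)-5-[(2E)-4-(tert-butyldiphenylsilyloxy)-3-methylbut-2-en-1-yl]-2,4,4-trimethylcyclohex-2-en-1-ol | CC(C)(C)[Si](c1ccccc1)(c1ccccc1)OC/C(C)=C/C[C@H]1C[C@H](O)C(C)=CC1(C)C | intermediate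
16 | tributyl[({(1S,5S)-5-[(2E)-4-(tert-butyldiphenylsilyloxy)-3-methylbut-2-en-1-yl]-2,4,4-trimethylcyclohex-2-en-1-yl}oxy)methyl]stannane | CC(C)(C)[Si](c1ccccc1)(c1ccccc1)OC/C(C)=C/C[C@H]1C[C@H](OC[Sn](CCCC)(CCCC)CCCC)C(C)=CC1(C)C | intermediate
17 | lithiomethyl ether from 16 (alkoxymethyllithium) | CC(C)(C)[Si](c1ccccc1)(c1ccccc1)OC/C(C)=C/C[C@H]1C[C@H](OC[Li])C(C)=CC1(C)C | intermediate
18 | {(1S,5R)-5-[(2E)-4-(tert-butyldiphenylsilyloxy)-3-methylbut-2-en-1-yl]-2,6,6-trimethylcyclohex-2-en-1-yl}methanol (2,6-trans) | CC(C)(C)[Si](c1ccccc1)(c1ccccc1)OC/C(C)=C/C[C@H]1CC=C(C)[C@H](CO)C1(C)C | intermediate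
19 | (1S,5R)-5-[(2E)-4-(tert-butyldiphenylsilyloxy)-3-methylbut-2-en-1-yl]-2,6,6-trimethylcyclohex-2-ene-1-carbaldehyde | CC(C)(C)[Si](c1ccccc1)(c1ccccc1)OC/C(C)=C/C[C@H]1CC=C(C)[C@H](C=O)C1(C)C | intermediate
20 | triethyl (E)-3-methyl-4-phosphonocrotonate, ethyl (2E)-4-(diethoxyphosphoryl)-3-methylbut-2-enoate | CCOC(=O)/C=C(\C)CP(=O)(OCC)OCC | starting material
21 | sodium salt of 20 (phosphonate carbanion) | [Na+].CCOC(=O)/C=C(\C)[CH-]P(=O)(OCC)OCC | intermediate
22 | ethyl (2E,4E)-5-{(1S,5R)-5-[(2E)-4-(tert-butyldiphenylsilyloxy)-3-methylbut-2-en-1-yl]-2,6,6-trimethylcyclohex-2-en-1-yl}-3-methylpenta-2,4-dienoate | CCOC(=O)/C=C(C)/C=C/[C@H]1C(C)=CC[C@H](C/C=C(\C)CO[Si](c2ccccc2)(c2ccccc2)C(C)(C)C)C1(C)C | intermediate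
23 | (2E,4E)-5-{(1S,5R)-5-[(2E)-4-(tert-butyldiphenylsilyloxy)-3-methylbut-2-en-1-yl]-2,6,6-trimethylcyclohex-2-en-1-yl}-3-methylpenta-2,4-dien-1-ol | OC/C=C(C)/C=C/[C@H]1C(C)=CC[C@H](C/C=C(\C)CO[Si](c2ccccc2)(c2ccccc2)C(C)(C)C)C1(C)C | intermediate
24 | [(2E,4E)-5-{(1S,5R)-5-[(2E)-4-(tert-butyldiphenylsilyloxy)-3-methylbut-2-en-1-yl]-2,6,6-trimethylcyclohex-2-en-1-yl}-3-methylpenta-2,4-dien-1-yl]triphenylphosphonium bromide | [Br-].CC(C)(C)[Si](c1ccccc1)(c1ccccc1)OC/C(C)=C/C[C@H]1CC=C(C)[C@H](/C=C/C(C)=C/C[P+](c2ccccc2)(c2ccccc2)c2ccccc2)C1(C)C | intermediate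
25 | [(2E,4E)-5-{(1S,5R)-5-[(2E)-4-hydroxy-3-methylbut-2-en-1-yl]-2,6,6-trimethylcyclohex-2-en-1-yl}-3-methylpenta-2,4-dien-1-yl]triphenylphosphonium bromide | [Br-].OC/C(C)=C/C[C@H]1CC=C(C)[C@H](/C=C/C(C)=C/C[P+](c2ccccc2)(c2ccccc2)c2ccccc2)C1(C)C | intermediate
26 | (5S)-5-(2,2-dimethoxyethyl)-2,4,4-trimethylcyclohex-2-en-1-one | COC(OC)C[C@H]1CC(=O)C(C)=CC1(C)C | intermediate
27 | (1R,5R)-5-(2,2-dimethoxyethyl)-2,4,4-trimethylcyclohex-2-en-1-ol (C4–OH cis to the C2 chain) | COC(OC)C[C@H]1C[C@@H](O)C(C)=CC1(C)C | intermediate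
28 | tributyl({[(1R,5R)-5-(2,2-dimethoxyethyl)-2,4,4-trimethylcyclohex-2-en-1-yl]oxy}methyl)stannane | COC(OC)C[C@H]1C[C@@H](OC[Sn](CCCC)(CCCC)CCCC)C(C)=CC1(C)C | intermediate
29 | lithiomethyl ether from 28 (alkoxymethyllithium) | COC(OC)C[C@H]1C[C@@H](OC[Li])C(C)=CC1(C)C | intermediate
30 | [(1R,5R)-5-(2,2-dimethoxyethyl)-2,6,6-trimethylcyclohex-2-en-1-yl]methanol (2,6-cis) | COC(OC)C[C@H]1CC=C(C)[C@@H](CO)C1(C)C | intermediate
31 | 2-[(1R,5R)-5-(hydroxymethyl)-4,6,6-trimethylcyclohex-3-en-1-yl]acetaldehyde | O=CC[C@H]1CC=C(C)[C@@H](CO)C1(C)C | intermediate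
32 | [(1R,5S)-2,6,6-trimethyl-5-(3-methylbut-2-en-1-yl)cyclohex-2-en-1-yl]methanol | CC(C)=CC[C@H]1CC=C(C)[C@@H](CO)C1(C)C | intermediate
33 | (1R,5S)-2,6,6-trimethyl-5-(3-methylbut-2-en-1-yl)cyclohex-2-ene-1-carbaldehyde | CC(C)=CC[C@H]1CC=C(C)[C@@H](C=O)C1(C)C | intermediate
34 | lithium salt of 20 (phosphonate carbanion) | [Li+].CCOC(=O)/C=C(\C)[CH-]P(=O)(OCC)OCC | intermediate
35 | ethyl (2E,4E)-3-methyl-5-[(1R,5S)-2,6,6-trimethyl-5-(3-methylbut-2-en-1-yl)cyclohex-2-en-1-yl]penta-2,4-dienoate | CC(C)=CC[C@H]1CC=C(C)[C@@H](/C=C/C(C)=C/C(=O)OCC)C1(C)C | intermediate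
36 | (2E,4E)-3-methyl-5-[(1R,5S)-2,6,6-trimethyl-5-(3-methylbut-2-en-1-yl)cyclohex-2-en-1-yl]penta-2,4-dien-1-ol | CC(C)=CC[C@H]1CC=C(C)[C@@H](/C=C/C(C)=C/CO)C1(C)C | intermediate
37 | {(2E,4E)-3-methyl-5-[(1R,5S)-2,6,6-trimethyl-5-(3-methylbut-2-en-1-yl)cyclohex-2-en-1-yl]penta-2,4-dien-1-yl}triphenylphosphonium bromide | [Br-].CC(C)=CC[C@H]1CC=C(C)[C@@H](/C=C/C(C)=C/C[P+](c2ccccc2)(c2ccccc2)c2ccccc2)C1(C)C | intermediate
38 | (2E,4E,6E)-2,7-dimethylocta-2,4,6-trienedial | O=C/C(C)=C/C=C/C=C(\C)C=O | starting material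
39 | ylide of 37 | CC(C)=CC[C@H]1CC=C(C)[C@@H](/C=C/C(C)=C/C=P(c2ccccc2)(c2ccccc2)c2ccccc2)C1(C)C | intermediate
40 | (2E,4E,6E,8E,10E,12E)-2,7,11-trimethyl-13-[(1R,5S)-2,6,6-trimethyl-5-(3-methylbut-2-en-1-yl)cyclohex-2-en-1-yl]trideca-2,4,6,8,10,12-hexaenal | CC(C)=CC[C@H]1CC=C(C)[C@@H](/C=C/C(C)=C/C=C/C(C)=C/C=C/C=C(\C)C=O)C1(C)C | intermediate
41 | ylide of 25 | OC/C(C)=C/C[C@H]1CC=C(C)[C@H](/C=C/C(C)=C/C=P(c2ccccc2)(c2ccccc2)c2ccccc2)C1(C)C | intermediate
42 | (all-E,2S,6R,2'R,6'S)-2'-[(2E)-4-hydroxy-3-methylbut-2-en-1-yl]-2-(3-methylbut-2-en-1-yl)-ε,ε-carotene, CNP0304855.1 | CC(C)=CC[C@H]1CC=C(C)[C@@H](/C=C/C(C)=C/C=C/C(C)=C/C=C/C=C(C)/C=C/C=C(C)/C=C/[C@H]2C(C)=CC[C@H](C/C=C(\C)CO)C2(C)C)C1(C)C | target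

Total step count: 30 steps.
Longest linear sequence: 19 steps (steps 1–7, 19–28, 29 and 30; the ring B branch through steps 1–7, 8–18 and step 30 is equally long).

Steps most likely to fail

Step 7 (Wharton transposition). The carbonyl of 9 sits between the quaternary C1 and the fully substituted epoxide carbon, so hydrazone formation may be too slow and opening of the oxirane by hydrazine or decomposition may overtake the fragmentation. The fallback replaces the carbonyl condensation by a radical fragmentation and sets out from 9. NaBH4 in MeOH reduces the ketone to the epoxy alcohol F1 (the carbinol configuration is immaterial). NaH, CS2 and MeI convert it into the S-methyl xanthate F2. Bu3SnH with AIBN in hot toluene then generates the C6 radical, which opens the adjacent oxirane to the C4 alkoxy radical and, after hydrogen transfer, should give 11 with the C4 configuration intact (Barton–McCombie deoxygenation with epoxide fragmentation), where the route is rejoined.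

Step 22 (Wittig–Still shift of the cis ether). The cis ether must place the C4–O bond and the C2 chain both axial, so the sigmatropic shift may be slow at −78 °C and the [1,2] shift or simple protonation of the carbanion may take over. The fallback uses a neutral, thermal one-carbon transfer and sets out from 27. Heating with N,N-dimethylformamide dimethyl acetal in xylene at 140 °C (Büchi [2,3] rearrangement through an alkoxy(amino)carbene, again suprafacial) should give the dimethylamide F3 with C7 on the face of the departed oxygen. LiEt3BH in THF then reduces the tertiary amide to the primary alcohol 30, where the route is rejoined.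

Step 26 (olefination of the cis aldehyde). Aldehyde 33 carries its α-stereocentre next to a hindered carbonyl, so even with the lithium salt, enolisation by the phosphonate anion may compete with addition, and the cis C6 configuration may be lost or the alkene may move into conjugation. The same risk, in milder form, applies to step 15. The fallback reverses the polarity so that C6 is never α to a carbonyl, and sets out from 32. A Mitsunobu reaction with 1-phenyl-1H-tetrazole-5-thiol (PPh3, diisopropyl azodicarboxylate) gives the tetrazolyl sulfide F4, and (NH4)6Mo7O24·4H2O with H2O2 in EtOH oxidises it to the tetrazolyl sulfone F5. Julia–Kocienski olefination of F5 (KN(SiMe3)2, THF, −78 °C) with ethyl (2E)-3-methyl-4-oxobut-2-enoate should then give the E C7=C8 bond and dienoate 35, where the route is rejoined.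

Further compounds
F1 | step 7 | 4-(2,2-dimethoxyethyl)-1,3,3-trimethyl-7-oxabicyclo[4.1.0]heptan-2-ol (epoxide as in 9, carbinol epimers) | COC(OC)C[C@H]1C[C@@H]2O[C@]2(C)C(O)C1(C)C
F2 | step 7 | O-[4-(2,2-dimethoxyethyl)-1,3,3-trimethyl-7-oxabicyclo[4.1.0]heptan-2-yl] S-methyl carbonodithioate | COC(OC)C[C@H]1C[C@@H]2O[C@]2(C)C(OC(=S)SC)C1(C)C
F3 | step 22 | (1R,5R)-5-(2,2-dimethoxyethyl)-N,N,2,6,6-pentamethylcyclohex-2-ene-1-carboxamide | COC(OC)C[C@H]1CC=C(C)[C@@H](C(=O)N(C)C)C1(C)C
F4 | step 26 | 1-phenyl-5-({[(1R,5S)-2,6,6-trimethyl-5-(3-methylbut-2-en-1-yl)cyclohex-2-en-1-yl]methyl}sulfanyl)-1H-tetrazole | CC(C)=CC[C@H]1CC=C(C)[C@@H](CSc2nnnn2-c2ccccc2)C1(C)C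
F5 | step 26 | 1-phenyl-5-({[(1R,5S)-2,6,6-trimethyl-5-(3-methylbut-2-en-1-yl)cyclohex-2-en-1-yl]methyl}sulfonyl)-1H-tetrazole | CC(C)=CC[C@H]1CC=C(C)[C@@H](CS(=O)(=O)c2nnnn2-c2ccccc2)C1(C)C
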